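**Plan** (germacrane numbering: ring C1–C10; lactone C6–O–C12(=O)–C11(=C13H2)–C7; C14 = methyl on C10; C15 = CH2O on C4)

- Retrosynthesis cuts, in order: the C15 acetate; the furanone O–C3 bond with the C1 carbonyl (back to a cyclic γ-hydroxy ynone C10(OH)–C1≡C2–C3=O); the C3–C4 bond of the ten-membered ring; the C8 angelate; the C7–C8 bond; the butenolide C7=C11 bond.
- Enabling feature: in the furanone ring (O, C10, C1, C2, C3) the unit O–C3=C2–C1=O is a β-alkoxy enone, a 1,3-diketone masked by the C10 oxygen. Written as its ynone, C3 becomes an aldehyde carbon beside a linear C1≡C2 unit, and C4 of the cis C4=C5 alkene becomes an alkenyl metal held cis to C6.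
- Forward: fragment A (C8–C10, C14, C1–C3) from (S)-lactic acid; fragment B (C4–C7, C11–C13, C15) as a 3-(bromomethyl)butenolide. Chromium allylation joins C7–C8 and gives the α-methylene lactone; angeloylation; Nozaki–Hiyama–Kishi closure of the carbocycle at C3–C4; oxidation and gold-catalysed hydrative cyclisation stitch the oxygen bridge across the ring; desilylation and acetylation.
- Stereochemistry: C10 from (S)-lactic acid by alkylation with self-regeneration of the stereocentre; C6 by catalytic asymmetric alkynylation; C7 and C8 relayed from C6 in the allylation; Z-C4=C5 from trans-hydroalumination/iodination; the Z-angelate from angelic acid; the C3 carbinol is transient.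

Key step: step 13

Assumption: in step 6 the (R,R)-ProPhenol–zinc catalyst is taken to add the alkynyl group to the Re face of (E)-but-2-enal and so give the (S)-carbinol; if the sense is the opposite, the (S,S)-ligand is used and nothing else changes.

**Route**

Step 1
Reactants: 1 (S)-lactic acid; 2 pivalaldehyde
Product: 3 (2S,5S)-2-tert-butyl-5-methyl-1,3-dioxolan-4-one
Conditions: TsOH·H2O (cat.), H2SO4 (cat.), pentane, reflux, Dean–Stark; crystallisation from pentane at −78 °C
Reagents that add atoms: none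
Why: Acid-catalysed acetalisation of the α-hydroxy acid with water removal; C5 keeps the lactic acid configuration and the acetal carbon C2 is set cis to the methyl group under thermodynamic control, the cis isomer being isolated by crystallisation.

Step 2
Reactants: 3 (2S,5S)-2-tert-butyl-5-methyl-1,3-dioxolan-4-one; 4 allyl bromide
Product: 5 (2S,5R)-2-tert-butyl-5-methyl-5-(prop-2-en-1-yl)-1,3-dioxolan-4-one
Conditions: LiN(iPr)2, THF, −78 °C; then 4, −78 → −20 °C
Reagents that add atoms: none
Why: Enolate alkylation with self-regeneration of the stereocentre: the planar lithium enolate is shielded on one face by the tert-butyl group at C2, so allyl bromide enters trans to it and the quaternary carbon (later C10) is formed as (5R).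

Step 3
Reactants: 5 (2S,5R)-2-tert-butyl-5-methyl-5-(prop-2-en-1-yl)-1,3-dioxolan-4-one
Product: 8 (3R)-3-methylhex-5-en-1-yn-3-ol, via lactol 6 (not isolated), via hydroxy aldehyde 7 (not isolated)
Conditions: iBu2AlH, CH2Cl2, −78 °C; MeOH; then K2CO3, dimethyl (1-diazo-2-oxopropyl)phosphonate, MeOH, 0 °C → rt
Reagents that add atoms: dimethyl (1-diazo-2-oxopropyl)phosphonate, CC(=O)C(=[N+]=[N-])P(=O)(OC)OC
Why: One-pot ester-to-alkyne conversion in which hydride reduction stops at the aluminium hemiacetal, methanolysis releases the α-hydroxy aldehyde with loss of pivalaldehyde, and Seyferth–Gilbert homologation with the Ohira–Bestmann reagent gives the terminal alkyne, the quaternary carbinol being untouched.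

Step 4
Reactants: 8 (3R)-3-methylhex-5-en-1-yn-3-ol
Product: 9 (4R)-1,1-diethoxy-4-methylhept-6-en-2-yn-4-ol
Conditions: EtMgBr (2.2 equiv), THF, 0 → 40 °C; HC(OEt)3, toluene, 80 °C
Reagents that add atoms: triethyl orthoformate, CCOC(OCC)OCC
Why: Double deprotonation gives the bromomagnesium alkoxide–acetylide, and the acetylide replaces one ethoxy group of the orthoformate (formylation of an alkynyl Grignard reagent as its acetal), with no stereocentre involved.

Step 5
Reactants: 9 (4R)-1,1-diethoxy-4-methylhept-6-en-2-yn-4-ol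
Product: 10 (3R)-6,6-diethoxy-3-hydroxy-3-methylhex-4-ynal
Conditions: O3, CH2Cl2, −78 °C; then PPh3, −78 °C → rt
Reagents that add atoms: ozone, [O-][O+]=O
Why: Ozonolysis with reductive work-up cleaves the terminal alkene much faster than the alkyne, and the acetal and the tertiary alcohol are inert at −78 °C.

Step 6
Reactants: 11 (E)-but-2-enal; 12 tert-butyl(diphenyl)(prop-2-yn-1-yloxy)silane
Product: 13 (2E,4S)-7-[(tert-butyldiphenylsilyl)oxy]hept-2-en-5-yn-4-ol
Conditions: Me2Zn, (R,R)-ProPhenol (10 mol%), Ph3P=O (20 mol%), toluene, 0 °C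
Reagents that add atoms: none
Why: Catalytic enantioselective alkynylation (1,2-addition of the zinc alkynylide to the enal) under control of the dinuclear zinc–ProPhenol catalyst sets the carbinol carbon (later C6) as (S).

Step 7
Reactants: 13 (2E,4S)-7-[(tert-butyldiphenylsilyl)oxy]hept-2-en-5-yn-4-ol
Product: 14 (2Z,4S,5E)-1-[(tert-butyldiphenylsilyl)oxy]-2-iodohepta-2,5-dien-4-ol
Conditions: NaAlH2(OCH2CH2OMe)2, THF, 0 °C → rt; then I2, THF, −78 °C
Reagents that add atoms: iodine, II
Why: Hydroxyl-directed trans-hydroalumination of the propargylic alcohol places aluminium on the alkyne carbon remote from the carbinol (later C4) and hydride on C5, and iodinolysis with retention gives the Z-alkenyl iodide with iodine cis to C6, the carbinol and the E-alkene being untouched.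

Step 8
Reactants: 14 (2Z,4S,5E)-1-[(tert-butyldiphenylsilyl)oxy]-2-iodohepta-2,5-dien-4-ol; 15 2-(bromomethyl)prop-2-enoic acid
Product: 16 (2Z,4S,5E)-1-[(tert-butyldiphenylsilyl)oxy]-2-iodohepta-2,5-dien-4-yl 2-(bromomethyl)prop-2-enoate
Conditions: iPrN=C=NiPr, DMAP (5 mol%), CH2Cl2, −20 → 0 °C
Reagents that add atoms: none
Why: Steglich esterification acylates the secondary alcohol on oxygen so that C6 keeps its configuration, and the low temperature and catalytic amount of DMAP limit substitution of the allylic bromide.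

Step 9
Reactants: 16 (2Z,4S,5E)-1-[(tert-butyldiphenylsilyl)oxy]-2-iodohepta-2,5-dien-4-yl 2-(bromomethyl)prop-2-enoate
Product: 17 (5S)-3-(bromomethyl)-5-[(1Z)-3-[(tert-butyldiphenylsilyl)oxy]-2-iodoprop-1-en-1-yl]furan-2(5H)-one
Conditions: second-generation Grubbs catalyst RuCl2(=CHPh)(H2IMes)(PCy3) (5 mol%), toluene, 60 °C
Reagents that add atoms: none
Why: Ring-closing metathesis in which the ruthenium carbene starts at the propenyl group and closes on the acrylate to the five-membered butenolide with loss of propene, the hindered iodoalkene taking no part and C6 being untouched.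

Step 10
Reactants: 17 (5S)-3-(bromomethyl)-5-[(1Z)-3-[(tert-butyldiphenylsilyl)oxy]-2-iodoprop-1-en-1-yl]furan-2(5H)-one; 10 (3R)-6,6-diethoxy-3-hydroxy-3-methylhex-4-ynal
Product: 18 (4R,5S)-5-[(1Z)-3-[(tert-butyldiphenylsilyl)oxy]-2-iodoprop-1-en-1-yl]-4-[(1S,3R)-6,6-diethoxy-1,3-dihydroxy-3-methylhex-4-yn-1-yl]-3-methylideneoxolan-2-one
Conditions: CrCl2 (3.5 equiv), THF, 0 °C → rt
Reagents that add atoms: none
Why: Chromium-mediated carbonyl allylation (Nozaki–Hiyama type) of the 2-(alkoxycarbonyl)allyl bromide, in which the allylchromium adds through its γ-carbon C7 on the butenolide face anti to the C6 side chain (trans lactone) and a chair Zimmerman–Traxler transition state with the ring-locked E-allyl unit and the aldehyde chain equatorial gives the anti C7/C8 relation, that is (8S), while the double bond moves to the exocyclic C11=C13 position and the alkenyl iodide stays inert in the absence of nickel.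

Step 11
Reactants: 18 the hydroxy lactone of step 10; 19 angelic acid, (2Z)-2-methylbut-2-enoic acid
Product: 21 8-O-angelate of 18, via mixed anhydride 20 (not isolated)
Conditions: 19, 2,4,6-Cl3C6H2COCl, Et3N, toluene, rt; then 18, toluene, 75 °C
Reagents that add atoms: 2,4,6-trichlorobenzoyl chloride, O=C(Cl)c1c(Cl)cc(Cl)cc1Cl (its atoms remain in 20 only)
Why: Yamaguchi-type esterification through the mixed anhydride without a nucleophilic catalyst acylates the secondary C8 hydroxyl with retention and keeps the Z geometry of the angeloyl group, the tertiary propargylic hydroxyl being too hindered to react.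

Step 12
Reactants: 21 8-O-angelate of 18
Product: 22 ynal: (1S,3R)-1-[(2S,3R)-2-[(1Z)-3-[(tert-butyldiphenylsilyl)oxy]-2-iodoprop-1-en-1-yl]-4-methylidene-5-oxooxolan-3-yl]-3-hydroxy-3-methyl-6-oxohex-4-yn-1-yl (2Z)-2-methylbut-2-enoate
Conditions: Amberlyst 15, acetone–H2O (20:1), rt
Reagents that add atoms: water, O
Why: Acid-catalysed acetal hydrolysis on a sulfonic acid resin releases the ynal under conditions that the tert-butyldiphenylsilyl ether, both esters, the lactone and the alkenyl iodide tolerate.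

Step 13
Reactants: 22 ynal
Product: 23 macrocyclic enynol: (6R,7R,8S,10R)-8-(angeloyloxy)-15-[(tert-butyldiphenylsilyl)oxy]-3,10-dihydroxygermacra-4Z,11(13)-dien-1-yn-12,6-olide, both C3 epimers
Conditions: CrCl2 (10 equiv), NiCl2 (1 mol% of the chromium), DMSO–THF (3:1), rt, slow addition to 0.002 M
Reagents that add atoms: none
Why: Zerovalent nickel (formed from NiCl2 and CrCl2) inserts into the C4–I bond, the alkenyl group passes to trivalent chromium with retention of the Z geometry, and the alkenylchromium adds to the C3 aldehyde to form the C3–C4 bond; this is an intramolecular Nozaki–Hiyama–Kishi reaction, whose closest precedent is the closure of strained ten-membered carbocycles and cyclic enediynes by organochromium addition to aldehydes. The ten-membered carbocycle C1–C10 closes in a 10-exo-trig mode on the aldehyde C=O. The new carbinol centre C3 is not controlled and need not be, because step 14 removes it and both epimers converge. The step needs chemoselectivity for the aldehyde over the α-methylene lactone, the two esters and the free tertiary alcohol, which the low basicity and carbonyl selectivity of alkenylchromium secure. It also needs ring closure to beat oligomerisation, which high dilution secures together with three elements of the substrate: the Z-C4=C5 alkene that holds C4 cis to C6, the rigid trans-fused lactone, and the linear C1≡C2 unit that removes transannular hydrogens and places C3 next to C4. The alkyne and the aldehyde oxidation level are the helpers: with the C10 hydroxyl they are the masked 1,3-diketone that steps 14 and 15 turn into the furanone.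

Step 14
Reactants: 23 macrocyclic enynol
Product: 24 macrocyclic ynone: (6R,7R,8S,10R)-8-(angeloyloxy)-15-[(tert-butyldiphenylsilyl)oxy]-10-hydroxy-3-oxogermacra-4Z,11(13)-dien-1-yn-12,6-olide
Conditions: Dess–Martin periodinane, CH2Cl2, 0 °C → rt
Reagents that add atoms: none
Why: Dess–Martin oxidation of the doubly activated (allylic and propargylic) secondary alcohol gives the cross-conjugated ynone from both C3 epimers, and the tertiary alcohol cannot be oxidised.

Step 15
Reactants: 24 macrocyclic ynone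
Product: 26 furanone silyl ether, via β-diketone 25 (not isolated)
Conditions: AuCl3 (5 mol%), H2O (2 equiv), CH2Cl2, rt
Reagents that add atoms: water, O
Why: Gold-catalysed hydrative cyclisation of a γ-hydroxy alkynone to a 3(2H)-furanone, in which conjugate hydration at C1 gives the β-diketone, the C10 hydroxyl adds to the C3 ketone (5-exo-trig) and loss of water forms the C2=C3 double bond, driven by release of the alkyne strain and leaving C10 untouched.

Step 16
Reactants: 26 furanone silyl ether: (6R,7R,8S,10R)-8-(angeloyloxy)-15-[(tert-butyldiphenylsilyl)oxy]-3,10-epoxy-1-oxogermacra-2,4Z,11(13)-trien-12,6-olide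
Product: 27 15-hydroxy furanone (the 15-deacetyl target)
Conditions: HF·pyridine, pyridine, THF, 0 °C → rt
Reagents that add atoms: none
Why: Fluoride cleavage of the silyl ether under buffered, weakly acidic conditions should leave the furanone, the α-methylene lactone and the angelate intact.

Step 17
Reactants: 27 15-hydroxy furanone
Product: 28 CNP0122132.1, (6R,7R,8S,10R)-15-acetoxy-8-(angeloyloxy)-3,10-epoxy-1-oxogermacra-2,4Z,11(13)-trien-12,6-olide
Conditions: Ac2O, pyridine, CH2Cl2, 0 °C → rt
Reagents that add atoms: acetic anhydride, CC(=O)OC(C)=O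
Why: Acetylation of the primary allylic alcohol with acetic anhydride and pyridine should give the target without touching any stereocentre.

**Compound list**

1 | (S)-lactic acid | C[C@H](O)C(=O)O | starting material
2 | pivalaldehyde | CC(C)(C)C=O | starting material
3 | (2S,5S)-2-tert-butyl-5-methyl-1,3-dioxolan-4-one | C[C@@H]1O[C@H](C(C)(C)C)OC1=O | intermediate
4 | allyl bromide | C=CCBr | starting material
5 | (2S,5R)-2-tert-butyl-5-methyl-5-(prop-2-en-1-yl)-1,3-dioxolan-4-one | C[C@]1(CC=C)O[C@H](C(C)(C)C)OC1=O | intermediate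
6 | (2S,5R)-2-tert-butyl-5-methyl-5-(prop-2-en-1-yl)-1,3-dioxolan-4-ol, both C4 epimers (lactol, not isolated) | C[C@]1(CC=C)O[C@H](C(C)(C)C)OC1O | intermediate
7 | (2R)-2-hydroxy-2-methylpent-4-enal (not isolated) | C=CC[C@@](C)(O)C=O | intermediate
8 | (3R)-3-methylhex-5-en-1-yn-3-ol | C=CC[C@@](C)(O)C#C | intermediate
9 | (4R)-1,1-diethoxy-4-methylhept-6-en-2-yn-4-ol | C=CC[C@@](C)(O)C#CC(OCC)OCC | intermediate
10 | (3R)-6,6-diethoxy-3-hydroxy-3-methylhex-4-ynal | O=CC[C@@](C)(O)C#CC(OCC)OCC | intermediate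
11 | (E)-but-2-enal | C/C=C/C=O | starting material
12 | tert-butyl(diphenyl)(prop-2-yn-1-yloxy)silane | C#CCO[Si](c1ccccc1)(c1ccccc1)C(C)(C)C | starting material
13 | (2E,4S)-7-[(tert-butyldiphenylsilyl)oxy]hept-2-en-5-yn-4-ol | C/C=C/[C@H](O)C#CCO[Si](c1ccccc1)(c1ccccc1)C(C)(C)C | intermediate
14 | (2Z,4S,5E)-1-[(tert-butyldiphenylsilyl)oxy]-2-iodohepta-2,5-dien-4-ol | C/C=C/[C@H](O)/C=C(\I)CO[Si](c1ccccc1)(c1ccccc1)C(C)(C)C | intermediate
15 | 2-(bromomethyl)prop-2-enoic acid | C=C(CBr)C(=O)O | starting material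
16 | (2Z,4S,5E)-1-[(tert-butyldiphenylsilyl)oxy]-2-iodohepta-2,5-dien-4-yl 2-(bromomethyl)prop-2-enoate | C/C=C/[C@H](OC(=O)C(=C)CBr)/C=C(\I)CO[Si](c1ccccc1)(c1ccccc1)C(C)(C)C | intermediate
17 | (5S)-3-(bromomethyl)-5-[(1Z)-3-[(tert-butyldiphenylsilyl)oxy]-2-iodoprop-1-en-1-yl]furan-2(5H)-one | BrCC1=C[C@@H](/C=C(\I)CO[Si](c2ccccc2)(c2ccccc2)C(C)(C)C)OC1=O | intermediate
18 | (4R,5S)-5-[(1Z)-3-[(tert-butyldiphenylsilyl)oxy]-2-iodoprop-1-en-1-yl]-4-[(1S,3R)-6,6-diethoxy-1,3-dihydroxy-3-methylhex-4-yn-1-yl]-3-methylideneoxolan-2-one | C=C1C(=O)O[C@H](/C=C(\I)CO[Si](c2ccccc2)(c2ccccc2)C(C)(C)C)[C@H]1[C@@H](O)C[C@@](C)(O)C#CC(OCC)OCC | intermediate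
19 | angelic acid, (2Z)-2-methylbut-2-enoic acid | C/C=C(/C)C(=O)O | starting material
20 | (2Z)-2-methylbut-2-enoic 2,4,6-trichlorobenzoic anhydride (not isolated) | C/C=C(/C)C(=O)OC(=O)c1c(Cl)cc(Cl)cc1Cl | intermediate
21 | 8-O-angelate of 18: (1S,3R)-1-[(2S,3R)-2-[(1Z)-3-[(tert-butyldiphenylsilyl)oxy]-2-iodoprop-1-en-1-yl]-4-methylidene-5-oxooxolan-3-yl]-6,6-diethoxy-3-hydroxy-3-methylhex-4-yn-1-yl (2Z)-2-methylbut-2-enoate | C=C1C(=O)O[C@H](/C=C(\I)CO[Si](c2ccccc2)(c2ccccc2)C(C)(C)C)[C@H]1[C@@H](OC(=O)/C(C)=C\C)C[C@@](C)(O)C#CC(OCC)OCC | intermediate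
22 | ynal: (1S,3R)-1-[(2S,3R)-2-[(1Z)-3-[(tert-butyldiphenylsilyl)oxy]-2-iodoprop-1-en-1-yl]-4-methylidene-5-oxooxolan-3-yl]-3-hydroxy-3-methyl-6-oxohex-4-yn-1-yl (2Z)-2-methylbut-2-enoate | C=C1C(=O)O[C@H](/C=C(\I)CO[Si](c2ccccc2)(c2ccccc2)C(C)(C)C)[C@H]1[C@@H](OC(=O)/C(C)=C\C)C[C@@](C)(O)C#CC=O | intermediate
23 | macrocyclic enynol: (6R,7R,8S,10R)-8-(angeloyloxy)-15-[(tert-butyldiphenylsilyl)oxy]-3,10-dihydroxygermacra-4Z,11(13)-dien-1-yn-12,6-olide, both C3 epimers | C=C1C(=O)O[C@@H]2/C=C(/CO[Si](c3ccccc3)(c3ccccc3)C(C)(C)C)C(O)C#C[C@](C)(O)C[C@H](OC(=O)/C(C)=C\C)[C@@H]12 | intermediate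
24 | macrocyclic ynone: (6R,7R,8S,10R)-8-(angeloyloxy)-15-[(tert-butyldiphenylsilyl)oxy]-10-hydroxy-3-oxogermacra-4Z,11(13)-dien-1-yn-12,6-olide | C=C1C(=O)O[C@@H]2/C=C(/CO[Si](c3ccccc3)(c3ccccc3)C(C)(C)C)C(=O)C#C[C@](C)(O)C[C@H](OC(=O)/C(C)=C\C)[C@@H]12 | intermediate
25 | macrocyclic β-diketone: (6R,7R,8S,10R)-8-(angeloyloxy)-15-[(tert-butyldiphenylsilyl)oxy]-10-hydroxy-1,3-dioxogermacra-4Z,11(13)-dien-12,6-olide (not isolated) | C=C1C(=O)O[C@@H]2/C=C(/CO[Si](c3ccccc3)(c3ccccc3)C(C)(C)C)C(=O)CC(=O)[C@](C)(O)C[C@H](OC(=O)/C(C)=C\C)[C@@H]12 | intermediate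
26 | furanone silyl ether: (6R,7R,8S,10R)-8-(angeloyloxy)-15-[(tert-butyldiphenylsilyl)oxy]-3,10-epoxy-1-oxogermacra-2,4Z,11(13)-trien-12,6-olide | C=C1C(=O)O[C@@H]2/C=C(/CO[Si](c4ccccc4)(c4ccccc4)C(C)(C)C)C3=CC(=O)[C@@](C)(C[C@H](OC(=O)/C(C)=C\C)[C@@H]12)O3 | intermediate
27 | 15-hydroxy furanone: (6R,7R,8S,10R)-8-(angeloyloxy)-15-hydroxy-3,10-epoxy-1-oxogermacra-2,4Z,11(13)-trien-12,6-olide | C=C1C(=O)O[C@@H]2/C=C(/CO)C3=CC(=O)[C@@](C)(C[C@H](OC(=O)/C(C)=C\C)[C@@H]12)O3 | intermediate
28 | CNP0122132.1: (6R,7R,8S,10R)-15-acetoxy-8-(angeloyloxy)-3,10-epoxy-1-oxogermacra-2,4Z,11(13)-trien-12,6-olide | C=C1C(=O)O[C@@H]2/C=C(/COC(C)=O)C3=CC(=O)[C@@](C)(C[C@H](OC(=O)/C(C)=C\C)[C@@H]12)O3 | target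

**Step count**

Total: 17 steps. Longest linear sequence: 13 steps (steps 1–5 and 10–17, from (S)-lactic acid); fragment B takes steps 6–9.

**Steps most likely to fail**

1. Step 13 (ring closure). Intermolecular coupling and protodeiodination may outrun closure of a strained ten-membered ring that holds an alkyne and a Z-alkene, so that the alkenylchromium is protonated or couples between molecules before it reaches the aldehyde. Fallback, setting out from 8 and coming back at 24: C3 is left out of the chain and brought in as carbon monoxide. Ozonolysis of 8 (O3, then PPh3) should give (3R)-3-hydroxy-3-methylpent-4-ynal F1. CrCl2-mediated allylation of F1 with 17, as in step 10, should give the terminal-alkyne hydroxy lactone F2. Angeloylation through 20, as in step 11, should give the terminal-alkyne angelate F3. An intramolecular carbonylative Sonogashira coupling (PdCl2(PPh3)2, CuI, CO at 1 atm, Et3N, THF, rt, high dilution) should then insert CO into the alkenyl–palladium bond, which forms C3–C4, and couple the acyl–palladium with the copper acetylide, which closes the ring, to give ynone 24 directly; steps 12 to 14 fall away.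

2. Step 10 (allylation). Simple diastereoselection at C8 may erode if boat or open transition states compete with the chair, while the C6 side chain should still enforce the trans lactone; the chromium alkoxide may also translactonise on long exposure. Fallback, setting out from 18 in admixture with its C8 epimer and coming back at 18: the mixture of 18 and the (8R)-epimer F4 is oxidised (Dess–Martin periodinane, pyridine, CH2Cl2) to the single C8 ketone F5. Corey–Bakshi–Shibata reduction ((R)-2-methyl-CBS-oxazaborolidine, catecholborane, toluene, −78 °C), with the branched C7 as the large group, should return 18, so that C8 no longer depends on the allylation transition state.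

3. Step 9 (metathesis). Closure onto the electron-poor 1,1-disubstituted bromomethyl acrylate may be slow, and the allylic bromide may consume catalyst or migrate. Fallback, setting out from 14 and coming back at 17: the bromide is introduced after the ring. Esterification of 14 with 2-{[(tert-butyldimethylsilyl)oxy]methyl}prop-2-enoic acid (iPrN=C=NiPr, DMAP) should give the silyloxymethyl acrylate F6. Ring-closing metathesis with the same ruthenium catalyst should give the silyloxymethyl butenolide F7. Selective cleavage of the primary tert-butyldimethylsilyl ether beside the tert-butyldiphenylsilyl ether (pyridinium p-toluenesulfonate, MeOH) should give the hydroxymethyl butenolide F8, and Appel bromination (CBr4, PPh3, CH2Cl2, 0 °C) should give 17.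

Further compounds
F1 | step 13 | (3R)-3-hydroxy-3-methylpent-4-ynal | O=CC[C@@](C)(O)C#C
F2 | step 13 | (4R,5S)-5-[(1Z)-3-[(tert-butyldiphenylsilyl)oxy]-2-iodoprop-1-en-1-yl]-4-[(1S,3R)-1,3-dihydroxy-3-methylpent-4-yn-1-yl]-3-methylideneoxolan-2-one | C=C1C(=O)O[C@H](/C=C(\I)CO[Si](c2ccccc2)(c2ccccc2)C(C)(C)C)[C@H]1[C@@H](O)C[C@@](C)(O)C#C
F3 | step 13 | (1S,3R)-1-[(2S,3R)-2-[(1Z)-3-[(tert-butyldiphenylsilyl)oxy]-2-iodoprop-1-en-1-yl]-4-methylidene-5-oxooxolan-3-yl]-3-hydroxy-3-methylpent-4-yn-1-yl (2Z)-2-methylbut-2-enoate | C=C1C(=O)O[C@H](/C=C(\I)CO[Si](c2ccccc2)(c2ccccc2)C(C)(C)C)[C@H]1[C@@H](OC(=O)/C(C)=C\C)C[C@@](C)(O)C#C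
F4 | step 10 | (4R,5S)-5-[(1Z)-3-[(tert-butyldiphenylsilyl)oxy]-2-iodoprop-1-en-1-yl]-4-[(1R,3R)-6,6-diethoxy-1,3-dihydroxy-3-methylhex-4-yn-1-yl]-3-methylideneoxolan-2-one (C8 epimer of 18) | C=C1C(=O)O[C@H](/C=C(\I)CO[Si](c2ccccc2)(c2ccccc2)C(C)(C)C)[C@H]1[C@H](O)C[C@@](C)(O)C#CC(OCC)OCC
F5 | step 10 | (4S,5S)-5-[(1Z)-3-[(tert-butyldiphenylsilyl)oxy]-2-iodoprop-1-en-1-yl]-4-[(3R)-6,6-diethoxy-3-hydroxy-3-methylhex-4-ynoyl]-3-methylideneoxolan-2-one (C8 ketone) | C=C1C(=O)O[C@H](/C=C(\I)CO[Si](c2ccccc2)(c2ccccc2)C(C)(C)C)[C@H]1C(=O)C[C@@](C)(O)C#CC(OCC)OCC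
F6 | step 9 | (2Z,4S,5E)-1-[(tert-butyldiphenylsilyl)oxy]-2-iodohepta-2,5-dien-4-yl 2-{[(tert-butyldimethylsilyl)oxy]methyl}prop-2-enoate | C/C=C/[C@H](OC(=O)C(=C)CO[Si](C)(C)C(C)(C)C)/C=C(\I)CO[Si](c1ccccc1)(c1ccccc1)C(C)(C)C
F7 | step 9 | (5S)-3-{[(tert-butyldimethylsilyl)oxy]methyl}-5-[(1Z)-3-[(tert-butyldiphenylsilyl)oxy]-2-iodoprop-1-en-1-yl]furan-2(5H)-one | CC(C)(C)[Si](C)(C)OCC1=C[C@@H](/C=C(\I)CO[Si](c2ccccc2)(c2ccccc2)C(C)(C)C)OC1=O
F8 | step 9 | (5S)-5-[(1Z)-3-[(tert-butyldiphenylsilyl)oxy]-2-iodoprop-1-en-1-yl]-3-(hydroxymethyl)furan-2(5H)-one | OCC1=C[C@@H](/C=C(\I)CO[Si](c2ccccc2)(c2ccccc2)C(C)(C)C)OC1=O
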